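Substrate is conserved in a closed flask, so whatever is charged ends either as target or as something else, and these two shares add up to the whole charge.

| setting | east | south | north-west | zeta | epsilon | theta |
|---|---|---|---|---|---|---|
| substrate | 0.076 M | 0.12 M | 0.054 M | 0.054 M | 0.054 M | 0.054 M |
| first nucleophile | 0.0513 M | 0.0513 M | 0.077 M | 0.0513 M | 0.0513 M | 0.0513 M |
| second nucleophile | 0.0486 M | 0.0486 M | 0.0486 M | 0.0486 M | 0.0486 M | 0.0486 M |
| protic impurity | 0.0108 M | 0.0108 M | 0.0108 M | 0.0108 M | 0.0108 M | 0.0108 M |
| temperature | 95 °C | 128 °C | 95 °C | 140 °C | 110 °C | 80 °C |
| remark | run made earlier | run made earlier | run made earlier |  |  |  |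
| time |  |  |  | 2.5 h | 2.5 h | 2.5 h |

| run | time / h | target / % | substrate / % |
|---|---|---|---|
| east | 2.00 | 33.8 | 0 |
| east | 4.00 | 35.4 | 0.3 |
| east | 6.00 | 35.1 | 0 |
| east | 12.0 | 34.2 | 0.6 |
| east | 25.0 | 35.7 | 0 |
| south | 0.333 | 25.9 | 1.2 |
| south | 1.33 | 24.3 | 0 |
| south | 2.50 | 24.7 | 0 |
| south | 4.00 | 23.3 | 0.2 |
| south | 5.00 | 25.2 | 0 |
| north-west | 2.00 | 42.7 | 0.5 |
| north-west | 4.00 | 41.0 | 1.6 |
| north-west | 6.00 | 42.1 | 0 |
| north-west | 12.0 | 39.5 | 0 |
| north-west | 25.0 | 43.0 | 0 |

(scatter of a reading: 1 percentage point)

- a reading or a percentage of target counts all its forms, free or not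

1. which flask leads in amount of target, in percent of the substrate charged ("all alike" within 1.5 percentage points) (zeta / epsilon / theta / all alike)
2. how much target is there at the end, in percent of the substrate charged: zeta
3. how much target is there at the end, in percent of the substrate charged: epsilon
4. how much target is there at the end, in percent of the substrate charged: theta

In the east run the substrate reads 0% at 2.00 h, and with a scatter of 1 percentage point I take that as a fall to a hundredth at least, which gives a halving time of at most 0.301 h. The time asked then holds 8.31 halvings at east's rate, though theta is colder and its rate is unread. Target stays flat from first reading to last, so I treat each end state as a partition. If target forms at a rate proportional to c(first nucleophile) against losses that do not involve it, then the odds of target against the rest grow in proportion to c(first nucleophile). But east charges less first nucleophile than substrate, and the target of its last reading equals 52.9% of its first nucleophile charge, so the charged concentration that I put in is an approximation.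

East averages 34.8% and north-west 41.7%, so their odds over c(first nucleophile) read 10.4 /M and 9.27 /M, although their substrate charges differ. I call the mean of these the capture constant at 95 °C, a selectivity factor, 9.85 /M. South averages 24.7%, which reads 6.39 /M, lower than at 95 °C.

Running the logarithm of the east and south values straight through temperature, I reckon 5.35 /M for zeta, 8.34 /M for epsilon and 13.0 /M for theta. Those give shares of 21.5%, 30.0% and 40.0%, with theta ahead, provided its substrate is consumed.

The forecast also names theta, with 22% for zeta, 29% for epsilon and 33% for theta. Its theta stands lower than mine, on the ground that “conversion in 2.5 h may be slightly incomplete”.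

Theta leads with 37.4%, against 27.0% in epsilon and 17.4% in zeta.

    first nucleophile + intermediate → target (k = 1000 /M/min, Ea = 37.0 kJ/mol)
    second nucleophile + protic impurity → quenched reagent (k = 2.10 /M/min, Ea = 62.0 kJ/mol)
    second nucleophile + intermediate → other capture product (k = 2400 /M/min, Ea = 48.0 kJ/mol)
    crystals ⇌ target, rate k4*(cs4 - [target]) while solid is left; crystals form when [target] > cs4 (solubility = 2.90 mM, k = 0.730 /min)
    intermediate → solvolysis product (k = 5.90 /min, Ea = 91.0 kJ/mol)
    substrate → intermediate (k = 0.150 /min, Ea = 113 kJ/mol)
    (constants at 80 °C)

Theta's substrate halves in 0.0770 h, so 2.5 h holds 32.5 halvings and conversion stands at 100%. Epsilon's share gives a capture constant of 7.23 /M, lower than the 9.85 /M read at 95 °C. The neighbour of epsilon with 0.087 M of first nucleophile then reckons to 38.6%, and that flask holds 37.6%.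

All runs come from a simulation with constants of no real substance; the scatter is artificial.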